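**Plan**

1. Retrosynthesis: C2–C3 is cut first, which turns the furanone into a nine-membered 4Z-enoate lactone whose C10 carries an acetyl group. Then C4=C5 (ring-closing metathesis) and the O10–C3 acyl bond are cut, then C7–C8 (radical conjugate addition) and C10–CH3.
2. Enabling feature: the furanone oxygen bridges C3 and C10. The ring O–C3 bond is therefore a masked ester of the C10 tertiary alcohol, and C1–C2 is a masked methyl ketone on the same carbon. The C2 enolate sits five atoms from C3, and the bond it forms spans the lactone ring.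
3. Forward order: tartrate acetonide → C10 carbinol (alkyne as latent acetyl) → decarboxylative Giese addition to the butenolide (γ-lactone in place) → α-methylene and C6 vinyl → O8 isovalerate, O9 MOM, O10 methacrylate → alkyne hydration → RCM (nine-membered lactone) → transannular Claisen/dehydration (furanone and ten-membered carbocycle together) → MOM removal.
4. Stereochemistry: C9 comes from L-tartaric acid; C8 is re-formed on the dioxolanyl radical trans to C9 (tartrate sense); C6 comes from (S)-5-(hydroxymethyl)furan-2(5H)-one and C7 from anti addition to it; C10 from chelation-controlled MeMgBr addition to an ynone; 4Z from ring size in the RCM.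

Key step: step 18

Remark: lobatin numbering (C1 ketone, C2=C3, C4(Me)=C5, C6–C10, lactone C11/C12/C13) is used for all intermediates; the SMILES strings fix the configurations.
Assumption: the tartrate enters as its commercial dimethyl ester acetonide and isovaleric acid as its commercial anhydride.

**Route**

Step 1
Reactants: 1 dimethyl (4R,5R)-2,2-dimethyl-1,3-dioxolane-4,5-dicarboxylate
Product: 2 (4R,5R)-5-(methoxycarbonyl)-2,2-dimethyl-1,3-dioxolane-4-carboxylic acid
Conditions: KOH (1.0 equiv), MeOH, 0 °C → rt; then aq. HCl to pH 3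
Reagents that add atoms: potassium hydroxide, [K+].[OH-]
Why: Mono-saponification of a C2-symmetric diester, in which the first carboxylate formed slows hydroxide attack on the second ester; the two esters are equivalent and no stereocentre is altered.

Step 2
Reactants: 2 (4R,5R)-5-(methoxycarbonyl)-2,2-dimethyl-1,3-dioxolane-4-carboxylic acid
Product: 3 methyl (4R,5R)-5-[methoxy(methyl)carbamoyl]-2,2-dimethyl-1,3-dioxolane-4-carboxylate
Conditions: MeNH(OMe)·HCl, EDC·HCl, HOBt, N-methylmorpholine, CH2Cl2, 0 °C → rt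
Reagents that add atoms: N,O-dimethylhydroxylamine hydrochloride, CNOC.Cl
Why: Carbodiimide amide coupling through the HOBt active ester gives the Weinreb amide and leaves the methyl ester and the acetonide alone.

Step 3
Reactants: 3 methyl (4R,5R)-5-[methoxy(methyl)carbamoyl]-2,2-dimethyl-1,3-dioxolane-4-carboxylate; 4 ethynyltri(propan-2-yl)silane
Product: 5 methyl (4R,5R)-2,2-dimethyl-5-[3-(triisopropylsilyl)prop-2-ynoyl]-1,3-dioxolane-4-carboxylate
Conditions: 4, n-BuLi, THF, −78 °C; then 3, −78 °C; aq. NH4Cl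
Reagents that add atoms: none
Why: Weinreb ketone synthesis, in which the lithium acetylide adds once to the chelating N-methoxy-N-methylamide and the tetrahedral chelate survives until quench, while a methyl ester is not attacked by an acetylide at −78 °C without Lewis acid activation.

Step 4
Reactants: 5 methyl (4R,5R)-2,2-dimethyl-5-[3-(triisopropylsilyl)prop-2-ynoyl]-1,3-dioxolane-4-carboxylate
Product: 6 methyl (4R,5R)-5-[(2S)-2-hydroxy-4-(triisopropylsilyl)but-3-yn-2-yl]-2,2-dimethyl-1,3-dioxolane-4-carboxylate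
Conditions: MeMgBr (1.2 equiv), THF, −78 °C; aq. NH4Cl
Reagents that add atoms: methylmagnesium bromide, C[Mg]Br
Why: Chelation-controlled Grignard 1,2-addition (Cram chelate model) in which magnesium bridges the ketone oxygen and the dioxolane oxygen on C9 and methyl enters from the chelate face that carries H-9 and not C8, which sets C10 (methyl as nucleophile and alkynyl as ketone substituent is the pairing that gives the required configuration); the silyl group blocks conjugate addition and the ynone reacts well before the ester.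

Step 5
Reactants: 6 methyl (4R,5R)-5-[(2S)-2-hydroxy-4-(triisopropylsilyl)but-3-yn-2-yl]-2,2-dimethyl-1,3-dioxolane-4-carboxylate
Product: 7 (4R,5R)-5-[(2S)-2-hydroxy-4-(triisopropylsilyl)but-3-yn-2-yl]-2,2-dimethyl-1,3-dioxolane-4-carboxylic acid
Conditions: LiOH·H2O, THF–H2O (3:1), 0 °C → rt; then aq. HCl to pH 3, 0 °C
Reagents that add atoms: lithium hydroxide, [Li+].[OH-]
Why: Ester saponification; the C-silyl alkyne is stable to hydroxide and the trans-dioxolane prevents lactonisation of the γ-hydroxy acid, and the configuration at C8 is of no consequence because this centre becomes the radical in step 7.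

Step 6
Reactants: 8 (5S)-5-(hydroxymethyl)furan-2(5H)-one
Product: 9 (5S)-5-{[tert-butyl(diphenyl)silyl]oxymethyl}furan-2(5H)-one
Conditions: TBDPSCl, imidazole, CH2Cl2, 0 °C → rt
Reagents that add atoms: tert-butyl(chloro)diphenylsilane, CC(C)(C)[Si](Cl)(c1ccccc1)c1ccccc1
Why: Silylation of the primary alcohol installs a bulky group that later shields one face of the butenolide.

Step 7
Reactants: 7 (4R,5R)-5-[(2S)-2-hydroxy-4-(triisopropylsilyl)but-3-yn-2-yl]-2,2-dimethyl-1,3-dioxolane-4-carboxylic acid; 9 (5S)-5-{[tert-butyl(diphenyl)silyl]oxymethyl}furan-2(5H)-one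
Product: 10 (4S,5S)-5-{[tert-butyl(diphenyl)silyl]oxymethyl}-4-{(4S,5R)-5-[(2S)-2-hydroxy-4-(triisopropylsilyl)but-3-yn-2-yl]-2,2-dimethyl-1,3-dioxolan-4-yl}oxolan-2-one
Conditions: [Ir{dF(CF3)ppy}2(dtbbpy)]PF6 (1 mol %), K2HPO4, DMF, blue LEDs, rt (9 in 1.5-fold excess)
Reagents that add atoms: none
Why: Photoredox decarboxylative Giese addition, in which the carboxylate is oxidised and loses CO2 to give the nucleophilic 1,3-dioxolan-4-yl radical; this adds to C7 of the butenolide anti to the C6 silyloxymethyl group and forms its bond trans to the bulky C9 substituent of the dioxolane, so C7 is set by the butenolide stereocentre and C8 is restored in the tartrate sense before reduction and protonation of the α-acyl radical.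

Step 8
Reactants: 10 (4S,5S)-5-{[tert-butyl(diphenyl)silyl]oxymethyl}-4-{(4S,5R)-5-[(2S)-2-hydroxy-4-(triisopropylsilyl)but-3-yn-2-yl]-2,2-dimethyl-1,3-dioxolan-4-yl}oxolan-2-one
Product: 13 (4S,5S)-5-{[tert-butyl(diphenyl)silyl]oxymethyl}-4-{(4S,5R)-5-[(2S)-2-hydroxy-4-(triisopropylsilyl)but-3-yn-2-yl]-2,2-dimethyl-1,3-dioxolan-4-yl}-3-methylideneoxolan-2-one, via Mannich base 11 (not isolated), via trimethylammonium iodide 12 (not isolated)
Conditions: LDA (2.3 equiv), THF, −78 °C; CH2=NMe2+ I−, −78 °C → rt; then MeI, MeOH, rt; then aq. NaHCO3, CH2Cl2, rt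
Reagents that add atoms: N,N-dimethylmethyleneiminium iodide (Eschenmoser's salt), C=[N+](C)C.[I-]
Why: Mannich reaction of the lithium lactone enolate (the extra base covers the tertiary hydroxyl; the silylated alkyne has no acidic proton) followed by exhaustive methylation and E1cB elimination, the standard α-methylenation of γ-lactones, in which C11 becomes sp2 so its configuration is irrelevant.

Step 9
Reactants: 13 (4S,5S)-5-{[tert-butyl(diphenyl)silyl]oxymethyl}-4-{(4S,5R)-5-[(2S)-2-hydroxy-4-(triisopropylsilyl)but-3-yn-2-yl]-2,2-dimethyl-1,3-dioxolan-4-yl}-3-methylideneoxolan-2-one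
Product: 14 (4S,5S)-5-(hydroxymethyl)-4-{(4S,5R)-5-[(2S)-2-hydroxybut-3-yn-2-yl]-2,2-dimethyl-1,3-dioxolan-4-yl}-3-methylideneoxolan-2-one
Conditions: TBAF (3 equiv), AcOH (3 equiv), THF, 0 °C → rt
Reagents that add atoms: none
Why: Fluoride cleaves both the O–Si and the C(sp)–Si bond in one operation, and acetic acid keeps the medium from becoming basic enough to harm the α-methylene lactone.

Step 10
Reactants: 14 (4S,5S)-5-(hydroxymethyl)-4-{(4S,5R)-5-[(2S)-2-hydroxybut-3-yn-2-yl]-2,2-dimethyl-1,3-dioxolan-4-yl}-3-methylideneoxolan-2-one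
Product: 15 (2S,3R)-3-{(4S,5R)-5-[(2S)-2-hydroxybut-3-yn-2-yl]-2,2-dimethyl-1,3-dioxolan-4-yl}-4-methylidene-5-oxooxolane-2-carbaldehyde
Conditions: Dess–Martin periodinane, NaHCO3, CH2Cl2, 0 °C → rt
Reagents that add atoms: none
Why: Dess–Martin oxidation of the primary alcohol under buffered, non-epimerising conditions; the tertiary alcohol cannot be oxidised.

Step 11
Reactants: 15 (2S,3R)-3-{(4S,5R)-5-[(2S)-2-hydroxybut-3-yn-2-yl]-2,2-dimethyl-1,3-dioxolan-4-yl}-4-methylidene-5-oxooxolane-2-carbaldehyde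
Product: 16 (4S,5R)-5-ethenyl-4-{(4S,5R)-5-[(2S)-2-hydroxybut-3-yn-2-yl]-2,2-dimethyl-1,3-dioxolan-4-yl}-3-methylideneoxolan-2-one
Conditions: CH2I2, Zn, Ti(OiPr)4, THF, rt
Reagents that add atoms: diiodomethane, ICI
Why: Takai-type methylenation with the geminal dizinc reagent is non-basic and aldehyde-selective, so the epimerisable α-acyloxy aldehyde is converted to the vinyl group without touching the lactone, its conjugated methylene or the acetonide.

Step 12
Reactants: 16 (4S,5R)-5-ethenyl-4-{(4S,5R)-5-[(2S)-2-hydroxybut-3-yn-2-yl]-2,2-dimethyl-1,3-dioxolan-4-yl}-3-methylideneoxolan-2-one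
Product: 17 (4R,5R)-5-ethenyl-3-methylidene-4-[(1S,2R,3S)-1,2,3-trihydroxy-3-methylpent-4-yn-1-yl]oxolan-2-one
Conditions: AcOH–H2O (4:1), 45 °C
Reagents that add atoms: none
Why: Acid-catalysed hydrolysis of the isopropylidene acetal under conditions too mild to ionise the tertiary propargylic alcohol or to open the lactone.

Step 13
Reactants: 17 (4R,5R)-5-ethenyl-3-methylidene-4-[(1S,2R,3S)-1,2,3-trihydroxy-3-methylpent-4-yn-1-yl]oxolan-2-one; 18 3-methylbutanoic anhydride
Product: 19 (1S,2R,3S)-1-[(2R,3S)-2-ethenyl-4-methylidene-5-oxooxolan-3-yl]-2,3-dihydroxy-3-methylpent-4-yn-1-yl 3-methylbutanoate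
Conditions: 18 (1.05 equiv), Et3N, DMAP (10 mol %), CH2Cl2, −40 °C
Reagents that add atoms: none
Why: DMAP-catalysed acylation under kinetic control should take the C8 hydroxyl, because the C9 hydroxyl is flanked by the fully substituted C10 and by two oxygen-bearing carbons (more hindered and less nucleophilic) and the tertiary C10 hydroxyl is inert at this temperature.

Step 14
Reactants: 19 (1S,2R,3S)-1-[(2R,3S)-2-ethenyl-4-methylidene-5-oxooxolan-3-yl]-2,3-dihydroxy-3-methylpent-4-yn-1-yl 3-methylbutanoate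
Product: 20 (1S,2R,3S)-1-[(2R,3S)-2-ethenyl-4-methylidene-5-oxooxolan-3-yl]-3-hydroxy-2-(methoxymethoxy)-3-methylpent-4-yn-1-yl 3-methylbutanoate
Conditions: MOMCl, iPr2NEt, Bu4NI (cat.), CH2Cl2, 0 °C → rt
Reagents that add atoms: chloromethyl methyl ether, COCCl
Why: O-alkylation with the small, reactive chloromethyl ether and a hindered amine protects the secondary C9 hydroxyl while the tertiary C10 hydroxyl reacts much more slowly, and the weak base does not promote acyl migration.

Step 15
Reactants: 20 (1S,2R,3S)-1-[(2R,3S)-2-ethenyl-4-methylidene-5-oxooxolan-3-yl]-3-hydroxy-2-(methoxymethoxy)-3-methylpent-4-yn-1-yl 3-methylbutanoate; 21 2-methylprop-2-enoyl chloride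
Product: 22 (3S,4R,5S)-5-[(2R,3S)-2-ethenyl-4-methylidene-5-oxooxolan-3-yl]-4-(methoxymethoxy)-3-methyl-5-[(3-methylbutanoyl)oxy]pent-1-yn-3-yl 2-methylprop-2-enoate
Conditions: 21, Et3N, DMAP, CH2Cl2, 0 °C → rt
Reagents that add atoms: none
Why: Acylation of the tertiary propargylic alcohol through the acylpyridinium ion (nucleophilic catalysis) is done while C1 is still an alkyne, which avoids α-ketol rearrangement and enolisation of the later ketone; the acid chloride has no α-hydrogen and cannot form a ketene.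

Step 16
Reactants: 22 (3S,4R,5S)-5-[(2R,3S)-2-ethenyl-4-methylidene-5-oxooxolan-3-yl]-4-(methoxymethoxy)-3-methyl-5-[(3-methylbutanoyl)oxy]pent-1-yn-3-yl 2-methylprop-2-enoate
Product: 23 (3R,4R,5S)-5-[(2R,3S)-2-ethenyl-4-methylidene-5-oxooxolan-3-yl]-4-(methoxymethoxy)-3-methyl-5-[(3-methylbutanoyl)oxy]-2-oxopentan-3-yl 2-methylprop-2-enoate
Conditions: Ph3PAuCl (5 mol %), AgSbF6 (5 mol %), H2O (5 equiv), 1,4-dioxane, rt
Reagents that add atoms: water, O
Why: Gold(I)-catalysed Markovnikov hydration of the terminal alkyne, assisted by the neighbouring ester carbonyl (5-exo attack on the gold-activated alkyne, then hydrolysis of the dioxolenium ion), gives the α-acyloxy methyl ketone and leaves the alkenes, the acetal and the esters untouched.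

Step 17
Reactants: 23 (3R,4R,5S)-5-[(2R,3S)-2-ethenyl-4-methylidene-5-oxooxolan-3-yl]-4-(methoxymethoxy)-3-methyl-5-[(3-methylbutanoyl)oxy]-2-oxopentan-3-yl 2-methylprop-2-enoate
Product: 24 nine-membered (4Z)-enoate lactone (6R,7S,8S,9R,10R): ring C3(=O)–O–C10–C9–C8–C7–C6–C5=C4(Me), with 10-acetyl, 10-methyl, 9-OMOM, 8-O-isovaleryl and the C6/C7-fused α-methylene-γ-lactone
Conditions: Hoveyda–Grubbs II catalyst (10 mol %), toluene (1 mM), 80 °C
Reagents that add atoms: none
Why: Ring-closing metathesis in which the catalyst loads on the monosubstituted C6 vinyl group and closes onto the methacrylate; the quaternary C10 and the γ-lactone fold the chain, high dilution suppresses dimerisation, a nine-membered ring can hold the trisubstituted enoate only in the Z form, and the 1,1-disubstituted electron-poor exocyclic methylene cannot compete.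

Step 18
Reactants: 24 nine-membered (4Z)-enoate lactone (6R,7S,8S,9R,10R)
Product: 26 9-O-(methoxymethyl)lobatin B, via bridged C3 hemiketal 25 (not isolated)
Conditions: MgBr2·OEt2, iPr2NEt, CH2Cl2, 0 °C → rt; then p-TsOH·H2O (cat.), CH2Cl2, rt
Reagents that add atoms: none
Why: Magnesium bromide binds the C1 ketone and its α-acyloxy oxygen, the hindered amine removes a C2 proton, and the magnesium enolate attacks the lactone carbonyl C3 to form C2–C3 and the bridged hemiketal alkoxide 25 (in equilibrium with the ring-opened 10-hydroxy-1,3-diketonate), from which acid removes water across C2–C3. The closest known reactions are the base-induced Claisen-type (Baker–Venkataraman-like) C-acylation of α-acyloxy ketones with cyclodehydration to 3(2H)-furanones and the Mg(II)/amine soft-enolisation acylation of ketones. The furanone ring (C10, C1, C2, C3, O) closes 5-exo-trig on the ester carbonyl, and the ten-membered carbocycle C1–C10 appears in the same event because the new bond spans the nine-membered lactone, so no separate macrocyclisation is needed. No stereocentre is created that survives (C3 of 25 becomes sp2), and C6–C10 and the 4Z alkene are carried over unchanged. The step needs ketone-over-ester enolisation, which the soft conditions secure (C10 is quaternary, so C2 is the only enolisable ketone position and esters are not enolised by MgBr2/amine). It also needs 1,2- over 1,4-addition, which is secured because attack at C3 closes a five-membered ring whereas attack at C5 would need a seven-membered ring at the hindered β-carbon of a Z-enoate; the vinylogous ester of the product drives the sequence.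

Step 19
Reactants: 26 9-O-(methoxymethyl)lobatin B
Product: 27 lobatin B
Conditions: Me2BBr, CH2Cl2, −78 °C; then aq. NaHCO3
Reagents that add atoms: none
Why: Lewis-acid cleavage of the methoxymethyl acetal, in which boron binds the methoxy oxygen and bromide cleaves the O–CH2 bond at −78 °C, frees the C9 hydroxyl on aqueous work-up without touching the isovalerate, the lactone or the vinylogous ester.

**Compound list**

1 | dimethyl (4R,5R)-2,2-dimethyl-1,3-dioxolane-4,5-dicarboxylate (dimethyl 2,3-O-isopropylidene-L-tartrate) | COC(=O)[C@@H]1OC(C)(C)O[C@H]1C(=O)OC | starting material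
2 | (4R,5R)-5-(methoxycarbonyl)-2,2-dimethyl-1,3-dioxolane-4-carboxylic acid | COC(=O)[C@@H]1OC(C)(C)O[C@H]1C(=O)O | intermediate
3 | methyl (4R,5R)-5-[methoxy(methyl)carbamoyl]-2,2-dimethyl-1,3-dioxolane-4-carboxylate | COC(=O)[C@@H]1OC(C)(C)O[C@H]1C(=O)N(C)OC | intermediate
4 | ethynyltri(propan-2-yl)silane | C#C[Si](C(C)C)(C(C)C)C(C)C | starting material
5 | methyl (4R,5R)-2,2-dimethyl-5-[3-(triisopropylsilyl)prop-2-ynoyl]-1,3-dioxolane-4-carboxylate | COC(=O)[C@@H]1OC(C)(C)O[C@H]1C(=O)C#C[Si](C(C)C)(C(C)C)C(C)C | intermediate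
6 | methyl (4R,5R)-5-[(2S)-2-hydroxy-4-(triisopropylsilyl)but-3-yn-2-yl]-2,2-dimethyl-1,3-dioxolane-4-carboxylate | COC(=O)[C@@H]1OC(C)(C)O[C@H]1[C@@](C)(O)C#C[Si](C(C)C)(C(C)C)C(C)C | intermediate
7 | (4R,5R)-5-[(2S)-2-hydroxy-4-(triisopropylsilyl)but-3-yn-2-yl]-2,2-dimethyl-1,3-dioxolane-4-carboxylic acid | OC(=O)[C@@H]1OC(C)(C)O[C@H]1[C@@](C)(O)C#C[Si](C(C)C)(C(C)C)C(C)C | intermediate
8 | (5S)-5-(hydroxymethyl)furan-2(5H)-one | O=C1O[C@H](CO)C=C1 | starting material
9 | (5S)-5-{[tert-butyl(diphenyl)silyl]oxymethyl}furan-2(5H)-one | O=C1O[C@H](CO[Si](c2ccccc2)(c2ccccc2)C(C)(C)C)C=C1 | intermediate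
10 | (4S,5S)-5-{[tert-butyl(diphenyl)silyl]oxymethyl}-4-{(4S,5R)-5-[(2S)-2-hydroxy-4-(triisopropylsilyl)but-3-yn-2-yl]-2,2-dimethyl-1,3-dioxolan-4-yl}oxolan-2-one | O=C1O[C@H](CO[Si](c2ccccc2)(c2ccccc2)C(C)(C)C)[C@H](C1)[C@@H]3OC(C)(C)O[C@H]3[C@@](C)(O)C#C[Si](C(C)C)(C(C)C)C(C)C | intermediate
11 | Mannich base: 3-[(dimethylamino)methyl] derivative of 10 (C3 epimers) | CN(C)CC1C(=O)O[C@H](CO[Si](c2ccccc2)(c2ccccc2)C(C)(C)C)[C@H]1[C@@H]3OC(C)(C)O[C@H]3[C@@](C)(O)C#C[Si](C(C)C)(C(C)C)C(C)C | intermediate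
12 | trimethylammonium iodide of 11 | C[N+](C)(C)CC1C(=O)O[C@H](CO[Si](c2ccccc2)(c2ccccc2)C(C)(C)C)[C@H]1[C@@H]3OC(C)(C)O[C@H]3[C@@](C)(O)C#C[Si](C(C)C)(C(C)C)C(C)C.[I-] | intermediate
13 | (4S,5S)-5-{[tert-butyl(diphenyl)silyl]oxymethyl}-4-{(4S,5R)-5-[(2S)-2-hydroxy-4-(triisopropylsilyl)but-3-yn-2-yl]-2,2-dimethyl-1,3-dioxolan-4-yl}-3-methylideneoxolan-2-one | C=C1C(=O)O[C@H](CO[Si](c2ccccc2)(c2ccccc2)C(C)(C)C)[C@H]1[C@@H]3OC(C)(C)O[C@H]3[C@@](C)(O)C#C[Si](C(C)C)(C(C)C)C(C)C | intermediate
14 | (4S,5S)-5-(hydroxymethyl)-4-{(4S,5R)-5-[(2S)-2-hydroxybut-3-yn-2-yl]-2,2-dimethyl-1,3-dioxolan-4-yl}-3-methylideneoxolan-2-one | C=C1C(=O)O[C@H](CO)[C@H]1[C@@H]3OC(C)(C)O[C@H]3[C@@](C)(O)C#C | intermediate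
15 | (2S,3R)-3-{(4S,5R)-5-[(2S)-2-hydroxybut-3-yn-2-yl]-2,2-dimethyl-1,3-dioxolan-4-yl}-4-methylidene-5-oxooxolane-2-carbaldehyde | C=C1C(=O)O[C@H](C=O)[C@H]1[C@@H]3OC(C)(C)O[C@H]3[C@@](C)(O)C#C | intermediate
16 | (4S,5R)-5-ethenyl-4-{(4S,5R)-5-[(2S)-2-hydroxybut-3-yn-2-yl]-2,2-dimethyl-1,3-dioxolan-4-yl}-3-methylideneoxolan-2-one | C=C1C(=O)O[C@H](C=C)[C@H]1[C@@H]3OC(C)(C)O[C@H]3[C@@](C)(O)C#C | intermediate
17 | (4R,5R)-5-ethenyl-3-methylidene-4-[(1S,2R,3S)-1,2,3-trihydroxy-3-methylpent-4-yn-1-yl]oxolan-2-one | C=C1C(=O)O[C@H](C=C)[C@H]1[C@H](O)[C@@H](O)[C@@](C)(O)C#C | intermediate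
18 | 3-methylbutanoic anhydride (isovaleric anhydride) | CC(C)CC(=O)OC(=O)CC(C)C | starting material
19 | (1S,2R,3S)-1-[(2R,3S)-2-ethenyl-4-methylidene-5-oxooxolan-3-yl]-2,3-dihydroxy-3-methylpent-4-yn-1-yl 3-methylbutanoate | C=C1C(=O)O[C@H](C=C)[C@H]1[C@H](OC(=O)CC(C)C)[C@@H](O)[C@@](C)(O)C#C | intermediate
20 | (1S,2R,3S)-1-[(2R,3S)-2-ethenyl-4-methylidene-5-oxooxolan-3-yl]-3-hydroxy-2-(methoxymethoxy)-3-methylpent-4-yn-1-yl 3-methylbutanoate | C=C1C(=O)O[C@H](C=C)[C@H]1[C@H](OC(=O)CC(C)C)[C@@H](OCOC)[C@@](C)(O)C#C | intermediate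
21 | 2-methylprop-2-enoyl chloride (methacryloyl chloride) | C=C(C)C(Cl)=O | starting material
22 | (3S,4R,5S)-5-[(2R,3S)-2-ethenyl-4-methylidene-5-oxooxolan-3-yl]-4-(methoxymethoxy)-3-methyl-5-[(3-methylbutanoyl)oxy]pent-1-yn-3-yl 2-methylprop-2-enoate | C=C1C(=O)O[C@H](C=C)[C@H]1[C@H](OC(=O)CC(C)C)[C@@H](OCOC)[C@@](C)(OC(=O)C(C)=C)C#C | intermediate
23 | (3R,4R,5S)-5-[(2R,3S)-2-ethenyl-4-methylidene-5-oxooxolan-3-yl]-4-(methoxymethoxy)-3-methyl-5-[(3-methylbutanoyl)oxy]-2-oxopentan-3-yl 2-methylprop-2-enoate | C=C1C(=O)O[C@H](C=C)[C@H]1[C@H](OC(=O)CC(C)C)[C@@H](OCOC)[C@@](C)(OC(=O)C(C)=C)C(C)=O | intermediate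
24 | nine-membered (4Z)-enoate lactone of the C10 tertiary alcohol (6R,7S,8S,9R,10R) with 10-acetyl, 9-OMOM, 8-O-isovaleryl and fused α-methylene-γ-lactone | C=C1C(=O)O[C@@H]2/C=C(/C)C(=O)O[C@@](C)(C(C)=O)[C@H](OCOC)[C@@H](OC(=O)CC(C)C)[C@@H]12 | intermediate
25 | bridged hemiketal (3-hydroxy-2,3-dihydro derivative of 26; O bridges C3 and C10, C4 cis to C9 on the five-membered ring) | C=C1C(=O)O[C@@H]2/C=C(/C)[C@@]3(O)CC(=O)[C@](C)(O3)[C@H](OCOC)[C@@H](OC(=O)CC(C)C)[C@@H]12 | intermediate
26 | 9-O-(methoxymethyl)lobatin B | C=C1C(=O)O[C@@H]2/C=C(/C)C3=CC(=O)[C@](C)(O3)[C@H](OCOC)[C@@H](OC(=O)CC(C)C)[C@@H]12 | intermediate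
27 | lobatin B (6R,7S,8S,9R,10R; 4Z) | C=C1C(=O)O[C@@H]2/C=C(/C)C3=CC(=O)[C@](C)(O3)[C@H](O)[C@@H](OC(=O)CC(C)C)[C@@H]12 | target

**Step count and risks**

Total step count: 19. Longest linear sequence: 18 steps (steps 1–5 and 7–19, from 1 to 27); step 6 is the one-step side branch.

Steps most likely to fail:

Step 17 (ring-closing metathesis). The ruthenium carbene formed at the C6 vinyl group may react with a second molecule faster than with the slow-reacting, electron-poor 1,1-disubstituted methacrylate, so oligomerisation or stalled turnover can replace closure of the strained nine-membered lactone. The fallback closes the same C4=C5 bond by olefination and sets out from 20. The tertiary hydroxyl of 20 is esterified with 2-[bis(2,2,2-trifluoroethoxy)phosphoryl]propanoic acid (DCC, DMAP) to give the phosphonopropionate alkyne F1. Gold-catalysed hydration as in step 16 gives the phosphonopropionate methyl ketone F2. Selective oxidative cleavage of the electron-richer C6 vinyl group (OsO4 cat., NaIO4, 2,6-lutidine) gives the C5 aldehyde F3. Intramolecular Still–Gennari olefination (K2CO3, 18-crown-6, toluene, high dilution) should then deliver the Z-enoate and return to the route at 24.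

Step 18 (transannular Claisen/dehydration). The enolate may be unable to reach the lactone carbonyl across the nine-membered ring, since the ester is held in a ring-imposed conformation; the ketone would then be returned or consumed by slower side processes. The fallback keeps the same C2–C3 bond formation but runs it before ring closure, and sets out from 23. Kinetic enolisation (LiHMDS, THF, −78 °C) and acyl transfer onto the methacrylate carbonyl give the open-chain hemiketal F4. Acid (p-TsOH) dehydrates it to the 5-isopropenyl-3(2H)-furanone diene F5. Ring-closing metathesis between the isopropenyl group and the C6 vinyl group (Grubbs second-generation catalyst, dilute toluene, 80 °C) then closes the ten-membered carbocycle and rejoins the route at 26.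

Step 13 (regioselective acylation). Discrimination between the C8 and C9 hydroxyls may be incomplete, or the ester may migrate from O8 to O9 during the following alkylation. The fallback introduces the ester last, when only one secondary hydroxyl is free, and sets out from 17. The far more size-sensitive TBSCl (imidazole, DMF, −20 °C) silylates the less hindered C8 hydroxyl to give the 8-O-TBS diol F6. MOMCl/iPr2NEt gives the 8-O-TBS 9-O-MOM ether F7, and HF·pyridine removes the silyl group to give the 9-O-MOM diol F8. Acylation of F8 with 18/DMAP can only take the secondary C8 hydroxyl (C10 is tertiary) and returns to the route at 20.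

Further compounds
F1 | step 17 | tertiary 2-[bis(2,2,2-trifluoroethoxy)phosphoryl]propanoate of 20 (alkyne) | C=C1C(=O)O[C@H](C=C)[C@H]1[C@H](OC(=O)CC(C)C)[C@@H](OCOC)[C@@](C)(OC(=O)C(C)P(=O)(OCC(F)(F)F)OCC(F)(F)F)C#C
F2 | step 17 | corresponding C10 methyl ketone | C=C1C(=O)O[C@H](C=C)[C@H]1[C@H](OC(=O)CC(C)C)[C@@H](OCOC)[C@@](C)(OC(=O)C(C)P(=O)(OCC(F)(F)F)OCC(F)(F)F)C(C)=O
F3 | step 17 | corresponding C5 aldehyde (C6 formyl lactone) | C=C1C(=O)O[C@H](C=O)[C@H]1[C@H](OC(=O)CC(C)C)[C@@H](OCOC)[C@@](C)(OC(=O)C(C)P(=O)(OCC(F)(F)F)OCC(F)(F)F)C(C)=O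
F4 | step 18 | open-chain hemiketal (5-hydroxy-5-isopropenyl-2-methyl-oxolan-3-one carrying the C6–C9 chain at C2) | C=C1C(=O)O[C@H](C=C)[C@H]1[C@H](OC(=O)CC(C)C)[C@@H](OCOC)[C@@]2(C)OC(O)(C(C)=C)CC2=O
F5 | step 18 | open-chain 5-isopropenyl-2-methyl-3(2H)-furanone diene | C=C1C(=O)O[C@H](C=C)[C@H]1[C@H](OC(=O)CC(C)C)[C@@H](OCOC)[C@@]2(C)OC(C(C)=C)=CC2=O
F6 | step 13 | 8-O-tert-butyldimethylsilyl ether of 17 | C=C1C(=O)O[C@H](C=C)[C@H]1[C@H](O[Si](C)(C)C(C)(C)C)[C@@H](O)[C@@](C)(O)C#C
F7 | step 13 | 8-O-tert-butyldimethylsilyl 9-O-methoxymethyl ether of 17 | C=C1C(=O)O[C@H](C=C)[C@H]1[C@H](O[Si](C)(C)C(C)(C)C)[C@@H](OCOC)[C@@](C)(O)C#C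
F8 | step 13 | 9-O-methoxymethyl ether of 17 (8,10-diol) | C=C1C(=O)O[C@H](C=C)[C@H]1[C@H](O)[C@@H](OCOC)[C@@](C)(O)C#C
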